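**Retrosynthetic overview**

1. Target 17 ⇐ hexabenzyl ether 16 (hydrogenolysis) ⇐ benzylic alcohol 15 by O1–C2 closure of ring C of the upper flavan unit ⇐ lactol 12 + Grignard reagent 14 (C2–aryl bond).
2. Lactol 12 ⇐ enal 8 + resorcinol 9. The strategy rests on ring A of the upper 4',7-dihydroxyflavan unit being a resorcinol: C4a is ortho to the oxygen on C8a (O1) and para to the C7 hydroxyl. Free resorcinol can therefore deliver C4a and O1 to a C2–C3–C4 enal carried on C8 of the epicatechin unit, forming C4–C4a and O1–C2 and setting C4.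
3. Enal 8 ⇐ 8-bromo-penta-O-benzylepicatechin 4 (Br–Li exchange, three-carbon formylation) ⇐ (−)-epicatechin 1, which supplies the lower rings A, B and C with both of their stereocentres.
4. Ring order: lower flavan from 1; upper ring A from 9; upper ring C first as the lactol (step 5), opened (step 7), then reclosed as the 2,4-cis flavan (step 8).

Key step: step 5

Assumption: the usual steric model for diarylprolinol silyl ether iminium ions (nucleophile anti to the CPh2OSiMe3 group on the E, s-trans ion) is taken to hold for enal 8, which assigns the (R)-catalyst to the 4S adduct; the (S)-catalyst would be used if the assignment proved reversed.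

**Step 1**
Reactants: 1 (−)-epicatechin
Product: 2 5,7,3',4'-tetra-O-benzyl-(−)-epicatechin
Conditions: BnBr (4.5 equiv), K2CO3 (5 equiv), DMF, 0 °C → rt
Reagents that add atoms: benzyl bromide, BrCc1ccccc1
Why: Williamson ether synthesis in which K2CO3 deprotonates only the four phenols, so the secondary 3-OH stays free and neither stereocentre is touched.

**Step 2**
Reactants: 2 5,7,3',4'-tetra-O-benzyl-(−)-epicatechin
Product: 3 3,5,7,3',4'-penta-O-benzyl-(−)-epicatechin
Conditions: NaH (1.5 equiv), BnBr (1.3 equiv), n-Bu4NI (cat.), THF/DMF, 0 °C → rt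
Reagents that add atoms: benzyl bromide, BrCc1ccccc1
Why: Williamson ether synthesis of the remaining secondary alcohol through its sodium alkoxide; with no free phenol left, ring C cannot open by a quinone methide, so C2 and C3 are not at risk.

**Step 3**
Reactants: 3 3,5,7,3',4'-penta-O-benzyl-(−)-epicatechin
Product: 4 8-bromo-3,5,7,3',4'-penta-O-benzyl-(−)-epicatechin
Conditions: NBS (1.0 equiv), CH2Cl2, −78 °C → rt
Reagents that add atoms: N-bromosuccinimide, O=C1CCC(=O)N1Br
Why: Electrophilic aromatic bromination; in 5,7-di-O-benzyl flavan-3-ol ethers C8 is the more reactive of the two free positions of ring A, so one equivalent of NBS at low temperature should give the 8-bromide.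

**Step 4**
Reactants: 4 8-bromo-3,5,7,3',4'-penta-O-benzyl-(−)-epicatechin; 5 (E)-3-(dimethylamino)acrolein
Product: 8 (E)-3-(penta-O-benzylepicatechin-8-yl)acrylaldehyde, via 8-lithio-penta-O-benzylepicatechin 6 (not isolated), via lithium aminoallyl alkoxide 7 (not isolated)
Conditions: n-BuLi (1.1 equiv), THF, −78 °C; 5 (1.5 equiv), −78 → 0 °C; 1 M HCl, THF, rt
Reagents that add atoms: water, O
Why: Bromine–lithium exchange followed by a vinylogous Bouveault formylation: the aryllithium adds to the carbonyl carbon of the vinylogous formamide, and acid hydrolysis of the amino allyl alkoxide with loss of dimethylamine unmasks the conjugated enal in its thermodynamic E geometry.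

**Step 5**
Reactants: 8 (E)-3-(penta-O-benzylepicatechin-8-yl)acrylaldehyde; 9 resorcinol
Product: 12 (4S)-4-(penta-O-benzylepicatechin-8-yl)chroman-2,7-diol, via iminium ion 10 (not isolated), via open-chain hydroxy aldehyde 11 (not isolated)
Conditions: (R)-α,α-diphenylprolinol trimethylsilyl ether (20 mol%), PhCO2H (20 mol%), 9 (3 equiv), CH2Cl2/MeCN (4:1, 0.5 M), rt, 48–96 h
Reagents that add atoms: none
Why: The (R)-amine condenses with enal 8 to the E, s-trans iminium ion 10, whose Si face at the β carbon is covered by the CPh2OSiMe3 group, so resorcinol adds through its C4 to the Re face (C4–C4a bond) and sets C4 of the new flavan unit as S under catalyst control, the remote epicatechin stereocentres having little say. Hydrolysis releases aldehyde 11, and the hydroxyl ortho to the new bond adds to the aldehyde carbon in a 6-exo-trig closure (O1–C2 bond) to give the pyran ring as lactol 12, an anomeric mixture at C2 that is of no consequence. Lactol formation withdraws the adduct from the reversible Friedel–Crafts step and so protects the C4 configuration. The closest known reaction is the diarylprolinol silyl ether catalysed Friedel–Crafts alkylation/hemiacetalisation of naphthols and electron-rich phenols with β-aryl enals to 4-arylchroman-2-ols. The step needs enantioface selection at the β carbon, supplied by the catalyst, and attack through resorcinol C4 (equivalent to C6) and not C2, secured by the bulk of the 2,6-dioxygenated β-aryl group. That same group lowers the electrophilicity of the iminium ion, which is why excess resorcinol, high concentration, an acid co-catalyst and a long reaction time are specified.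

**Step 6**
Reactants: 13 1-(benzyloxy)-4-bromobenzene
Product: 14 4-(benzyloxy)phenylmagnesium bromide
Conditions: Mg turnings (1.2 equiv), I2 (cat.), THF, 50 °C; used as a ca. 0.8 M solution
Reagents that add atoms: magnesium, [Mg]
Why: Grignard reagent formation by insertion of magnesium into the aryl C–Br bond; the benzyl ether is inert.

**Step 7**
Reactants: 12 (4S)-4-(penta-O-benzylepicatechin-8-yl)chroman-2,7-diol; 14 4-(benzyloxy)phenylmagnesium bromide
Product: 15 (3S)-1-[4-(benzyloxy)phenyl]-3-(2,4-dihydroxyphenyl)-3-(penta-O-benzylepicatechin-8-yl)propan-1-ol (carbinol epimers)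
Conditions: 14 (5 equiv), THF, 0 °C → rt; sat. aq. NH4Cl
Reagents that add atoms: none
Why: Grignard addition to a lactol: two equivalents deprotonate the phenol and the lactol hydroxyl, the magnesium lactolate opens to the aldehyde and a further equivalent adds to it; the new carbinol centre forms as a mixture that step 8 erases, and C4 is not affected.

**Step 8**
Reactants: 15 (3S)-1-[4-(benzyloxy)phenyl]-3-(2,4-dihydroxyphenyl)-3-(penta-O-benzylepicatechin-8-yl)propan-1-ol
Product: 16 (2S,4S)-2-[4-(benzyloxy)phenyl]-4-(penta-O-benzylepicatechin-8-yl)chroman-7-ol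
Conditions: TsOH·H2O (10 mol%), CH2Cl2 (0.01 M), 0 °C → rt
Reagents that add atoms: none
Why: Acid-catalysed SN1 cycloetherification: the 4-benzyloxybenzylic alcohol ionises under mild acid and the phenol ortho to C4 traps the cation (O1–C2); because the ionisation is reversible, the more stable 2,4-cis flavan with both aryl groups pseudo-equatorial should prevail, which sets C2 as S relative to the fixed C4.

**Step 9**
Reactants: 16 (2S,4S)-2-[4-(benzyloxy)phenyl]-4-(penta-O-benzylepicatechin-8-yl)chroman-7-ol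
Product: 17 (2R,3R)-2-(3,4-dihydroxyphenyl)-8-[(2S,4S)-7-hydroxy-2-(4-hydroxyphenyl)chroman-4-yl]chroman-3,5,7-triol (CNP0298337.1)
Conditions: H2 (1 atm), Pd(OH)2/C, THF/MeOH (1:1), rt
Reagents that add atoms: none
Why: Catalytic hydrogenolysis of the six benzyl ethers; the cyclic benzylic ethers of both pyran rings and the diarylmethine C4 are not expected to cleave under these mild conditions, so no stereocentre is affected.

**Compound list**

1 | (−)-epicatechin | Oc1cc(O)c2c(c1)O[C@H](c1ccc(O)c(O)c1)[C@H](O)C2 | starting material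
2 | 5,7,3',4'-tetra-O-benzyl-(−)-epicatechin | C(c1ccccc1)Oc1cc(OCc3ccccc3)c2c(c1)O[C@H](c1ccc(OCc3ccccc3)c(OCc3ccccc3)c1)[C@H](O)C2 | intermediate
3 | 3,5,7,3',4'-penta-O-benzyl-(−)-epicatechin | C(c1ccccc1)Oc1cc(OCc3ccccc3)c2c(c1)O[C@H](c1ccc(OCc3ccccc3)c(OCc3ccccc3)c1)[C@H](OCc1ccccc1)C2 | intermediate
4 | 8-bromo-3,5,7,3',4'-penta-O-benzyl-(−)-epicatechin | Brc1c(OCc2ccccc2)cc(OCc2ccccc2)c2c1O[C@H](c1ccc(OCc3ccccc3)c(OCc3ccccc3)c1)[C@H](OCc1ccccc1)C2 | intermediate
5 | (E)-3-(dimethylamino)acrolein | CN(C)/C=C/C=O | starting material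
6 | 8-lithio-penta-O-benzylepicatechin | [Li]c1c(OCc2ccccc2)cc(OCc2ccccc2)c2c1O[C@H](c1ccc(OCc3ccccc3)c(OCc3ccccc3)c1)[C@H](OCc1ccccc1)C2 | intermediate
7 | lithium (E)-3-(dimethylamino)-1-(penta-O-benzylepicatechin-8-yl)prop-2-en-1-olate (carbinol epimers) | CN(C)/C=C/C(O[Li])c1c(OCc2ccccc2)cc(OCc2ccccc2)c2c1O[C@H](c1ccc(OCc3ccccc3)c(OCc3ccccc3)c1)[C@H](OCc1ccccc1)C2 | intermediate
8 | (E)-3-(penta-O-benzylepicatechin-8-yl)acrylaldehyde | O=C/C=C/c1c(OCc2ccccc2)cc(OCc2ccccc2)c2c1O[C@H](c1ccc(OCc3ccccc3)c(OCc3ccccc3)c1)[C@H](OCc1ccccc1)C2 | intermediate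
9 | resorcinol | Oc1cccc(O)c1 | starting material
10 | iminium ion of enal 8 and (R)-α,α-diphenylprolinol trimethylsilyl ether (cation, E at C=N and C=C) | C[Si](C)(C)OC(c1ccccc1)(c1ccccc1)[C@H]1CCC/[N+]1=C\C=C\c1c(OCc2ccccc2)cc(OCc2ccccc2)c2c1O[C@H](c1ccc(OCc3ccccc3)c(OCc3ccccc3)c1)[C@H](OCc1ccccc1)C2 | intermediate
11 | (3S)-3-(2,4-dihydroxyphenyl)-3-(penta-O-benzylepicatechin-8-yl)propanal | O=CC[C@H](c1c(OCc2ccccc2)cc(OCc2ccccc2)c2c1O[C@H](c1ccc(OCc3ccccc3)c(OCc3ccccc3)c1)[C@H](OCc1ccccc1)C2)c1ccc(O)cc1O | intermediate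
12 | (4S)-4-(penta-O-benzylepicatechin-8-yl)chroman-2,7-diol (lactol, C2 anomers) | OC1C[C@H](c2c(OCc3ccccc3)cc(OCc3ccccc3)c3c2O[C@H](c2ccc(OCc4ccccc4)c(OCc4ccccc4)c2)[C@H](OCc2ccccc2)C3)c2ccc(O)cc2O1 | intermediate
13 | 1-(benzyloxy)-4-bromobenzene | Brc1ccc(OCc2ccccc2)cc1 | starting material
14 | 4-(benzyloxy)phenylmagnesium bromide | Br[Mg]c1ccc(OCc2ccccc2)cc1 | intermediate
15 | (3S)-1-[4-(benzyloxy)phenyl]-3-(2,4-dihydroxyphenyl)-3-(penta-O-benzylepicatechin-8-yl)propan-1-ol (C1 epimers) | OC(C[C@H](c1c(OCc2ccccc2)cc(OCc2ccccc2)c2c1O[C@H](c1ccc(OCc3ccccc3)c(OCc3ccccc3)c1)[C@H](OCc1ccccc1)C2)c1ccc(O)cc1O)c1ccc(OCc2ccccc2)cc1 | intermediate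
16 | (2S,4S)-2-[4-(benzyloxy)phenyl]-4-(penta-O-benzylepicatechin-8-yl)chroman-7-ol (2,4-cis) | C(c1ccccc1)Oc1ccc([C@@H]2C[C@H](c3c(OCc5ccccc5)cc(OCc5ccccc5)c4c3O[C@H](c3ccc(OCc5ccccc5)c(OCc5ccccc5)c3)[C@H](OCc3ccccc3)C4)c3ccc(O)cc3O2)cc1 | intermediate
17 | (2R,3R)-2-(3,4-dihydroxyphenyl)-8-[(2S,4S)-7-hydroxy-2-(4-hydroxyphenyl)chroman-4-yl]chroman-3,5,7-triol (CNP0298337.1) | Oc1ccc([C@@H]2C[C@H](c3c(O)cc(O)c4c3O[C@H](c3ccc(O)c(O)c3)[C@H](O)C4)c3ccc(O)cc3O2)cc1 | target

**Step count and risks**

Total step count: 9. Longest linear sequence: 8 (steps 1–5 and 7–9 from (−)-epicatechin; step 6 is a one-step side branch).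

Steps most likely to fail:

1. Step 5 (key step). The iminium ion of 8 is stabilised by the 2,4,6-trioxygenated aryl group and screened by its two ortho substituents. Conjugate addition of resorcinol may therefore stall, give way to 1,2-addition at the aldehyde carbon, or proceed with poor facial selectivity. The fallback builds ring C by cycloaddition instead of annulation and sets out from bromide 4. Bromine–lithium exchange (n-BuLi, THF, −78 °C) and addition of the aryllithium to the sodium phenoxide of 4-(benzyloxy)-2-hydroxybenzaldehyde (pre-formed with NaH) should give [4-(benzyloxy)-2-hydroxyphenyl](penta-O-benzylepicatechin-8-yl)methanol F1 as a carbinol mixture. A chiral BINOL-derived N-triflylphosphoramide (5 mol%, CH2Cl2, rt) should dehydrate it to the ortho-quinone methide, which enters the known Brønsted acid catalysed inverse-demand [4+2] cycloaddition with 4-(benzyloxy)styrene. This should give (2S,4S)-7-(benzyloxy)-2-[4-(benzyloxy)phenyl]-4-(penta-O-benzylepicatechin-8-yl)chroman F2. The cis relationship comes from the endo-type transition state and the absolute sense from the catalyst enantiomer; the other cis product is a diastereomer and separable. Hydrogenolysis of the seven benzyl ethers under the conditions of step 9 comes back to the route at target 17.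

2. Step 8. Equilibration at C2 may be incomplete and leave a cis/trans mixture, or the acid may ionise the diarylmethine C4 with loss of the epicatechin unit. The fallback sets C2 by hydrogenation and sets out from diol 15. MnO2 (CH2Cl2, rt) should oxidise only the benzylic alcohol to (3S)-1-[4-(benzyloxy)phenyl]-3-(2,4-dihydroxyphenyl)-3-(penta-O-benzylepicatechin-8-yl)propan-1-one F3. Cyclodehydration (PPTS, toluene, 80 °C, molecular sieves) should give (4S)-2-[4-(benzyloxy)phenyl]-4-(penta-O-benzylepicatechin-8-yl)-4H-chromen-7-ol F4. Hydrogen over Pd/C (THF/MeOH, rt) should add to C2=C3 from the face opposite the C4 aryl group, which gives the 2,4-cis flavan, and remove the six benzyl groups in the same operation, so the sequence comes back at target 17.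

3. Step 4. The hindered aryllithium 6 may be protonated or add incompletely to the vinylogous formamide, and the acid unmasking may stop short of the enal. The fallback replaces the three-carbon formylation by a one-carbon formylation and a two-carbon olefination and sets out from bromide 4. Bromine–lithium exchange (n-BuLi, THF, −78 °C) and a DMF quench should give penta-O-benzylepicatechin-8-carbaldehyde F5. Wittig olefination with (triphenylphosphoranylidene)acetaldehyde, Ph3P=CHCHO (toluene, 90 °C), comes back to the route at enal 8.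

**Further compounds**

F1 | step 5 | [4-(benzyloxy)-2-hydroxyphenyl](penta-O-benzylepicatechin-8-yl)methanol (carbinol epimers) | OC(c1ccc(OCc2ccccc2)cc1O)c1c(OCc2ccccc2)cc(OCc2ccccc2)c2c1O[C@H](c1ccc(OCc3ccccc3)c(OCc3ccccc3)c1)[C@H](OCc1ccccc1)C2
F2 | step 5 | (2S,4S)-7-(benzyloxy)-2-[4-(benzyloxy)phenyl]-4-(penta-O-benzylepicatechin-8-yl)chroman | C(c1ccccc1)Oc1ccc([C@@H]2C[C@H](c3c(OCc5ccccc5)cc(OCc5ccccc5)c4c3O[C@H](c3ccc(OCc5ccccc5)c(OCc5ccccc5)c3)[C@H](OCc3ccccc3)C4)c3ccc(OCc5ccccc5)cc3O2)cc1
F3 | step 8 | (3S)-1-[4-(benzyloxy)phenyl]-3-(2,4-dihydroxyphenyl)-3-(penta-O-benzylepicatechin-8-yl)propan-1-one | O=C(C[C@H](c1c(OCc2ccccc2)cc(OCc2ccccc2)c2c1O[C@H](c1ccc(OCc3ccccc3)c(OCc3ccccc3)c1)[C@H](OCc1ccccc1)C2)c1ccc(O)cc1O)c1ccc(OCc2ccccc2)cc1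
F4 | step 8 | (4S)-2-[4-(benzyloxy)phenyl]-4-(penta-O-benzylepicatechin-8-yl)-4H-chromen-7-ol | C(c1ccccc1)Oc1ccc(C2=C[C@H](c3c(OCc5ccccc5)cc(OCc5ccccc5)c4c3O[C@H](c3ccc(OCc5ccccc5)c(OCc5ccccc5)c3)[C@H](OCc3ccccc3)C4)c3ccc(O)cc3O2)cc1
F5 | step 4 | penta-O-benzylepicatechin-8-carbaldehyde | O=Cc1c(OCc2ccccc2)cc(OCc2ccccc2)c2c1O[C@H](c1ccc(OCc3ccccc3)c(OCc3ccccc3)c1)[C@H](OCc1ccccc1)C2
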